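## The problem

Compound 20 is (2S,3S,5R)-5-[(1R)-1-hydroxydec-9-enyl]-2-pentyltetrahydrofuran-3-yl hexadecanoate. The ring is numbered O1, C2 (pentyl), C3 (ester oxygen), C4, C5; the carbinol carbon on C5 is C1' and the pentyl carbons are C1''–C5''. The ring carries three stereocentres, with pentyl and acyloxy cis (C2/C3) and the two carbon substituents trans (C2/C5); a fourth stereocentre sits at C1', threo to C5. C1' lies outside every ring-forming event and is most safely bought. C3 can pass its configuration to C5 through a chelate-controlled 1,3-syn reduction, and C3 can dictate C2 reliably only if the two are tied into a small fused ring. Two secondary oxygens (C3, C1') must be told apart because only C3 bears the palmitate, and that ester will not survive hydride, hard nucleophiles or hydroxide, so it must arrive after the last reduction. The monosubstituted C9'=C10' alkene forbids hydrogenation, ozonolysis, hydroboration and free electrophilic halogen, and must be spared by any alkene-activating metal. The feature that opens the structure is that the C2–C1'' and C3–O bonds are cis: with C1'' and C2'' they form the backbone of a cis-fused γ-lactone, C3–O–C2''(=O)–C1''–C2, a 2,6-dioxabicyclo[3.3.0]octan-3-one. An alkene, two hydroxyls and carbon monoxide can close both of its rings in one oxidative carbonylation.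

## Retrosynthesis

**20 back to 18.** The last operation is release of the C1' hydroxyl from the tert-butyldiphenylsilyl (TBDPS) ether 19, so no step has to distinguish two free secondary alcohols. In 19 the pentyl chain is cut between C2'' and C3'': n-Pr2CuLi is joined to primary tosylate 18. A cut one bond further in or out gains nothing, whereas this one leaves exactly the two carbons that the lactone of the key step supplies. The palmitate is already present in 18. With a free C3 hydroxyl, the alkoxide would sit four atoms from the sulfonate and close a second tetrahydrofuran, so the ester acts as its own protecting group. The forward step is asked only to displace a primary sulfonate beside an ester, a silyl ether and an isolated alkene.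

**18 back to 14.** Tosylate and palmitate mark a primary and a secondary hydroxyl, that is diol 15 (sulfonylated, then acylated with 16 through hydroxy tosylate 17). Such a 1,4-diol is the hydride-reduction product of γ-lactone 14. Opening the lactone with a carbon nucleophile, or olefinating the derived lactol, would leave a ketone or an internal alkene to be removed in the presence of the terminal alkene; reduction avoids both. In 14 the C3 oxygen and C2'' are masked in one function, so C3 never needs a protecting group.

**14 back to 12 and 13 (key disconnection).** Three bonds are cut: O1–C2, C1''–C2'' and the lactone O–C2''. What remains is the open-chain ene-diol 12 and carbon monoxide 13. Cuts that form only O1–C2 (haloetherification, epoxide opening) leave a one-carbon stub and rely on allylic induction for the 2,3-cis relationship. Here CO delivers C2'' and the second ring makes cis obligatory. The precursor has no ring and one stereocentre fewer. The forward reaction must add the C5 hydroxyl to the internal alkene carbon, must leave the remote C14=C15 alkene alone, and needs the C6 oxygen blocked. TBDPS is chosen because it also withstands AcOH/CuCl2, LiAlH4 and the cuprate and does not migrate to a neighbouring hydroxyl.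

**12 back to 7 and 8.** The C5 carbinol is traced to ketone 10, to be reduced under 1,3-chelate control by the C3 hydroxyl (boron chelate 11). Ketone 10 is cut at C3–C4 into methyl ketone 7 (as enol borinate 9) and acrolein 8. A cut at C4–C5 would need a vinyl ketone enolate or leave C3 to an uncontrolled vinyl addition; a cut at C5–C6 would need an α-oxygenated carbanion. The price of the aldol cut is that C3 is 1,4 to the only stereocentre of 7, so the aldol must be reagent-controlled; once C3 is set, C5 follows.

**7 back to 1 and 2.** Removing the methyl group leads to ester 5 (through N-methoxy-N-methylamide 6), removing the silyl group to α-hydroxy ester 4. Ester 4 is cut between C3 and C4 into methyl (R)-glycidate 2 and magnesium reagent 3 from 8-bromooct-1-ene 1. Auxiliary-based α-hydroxylation of undec-10-enoic acid is reliable but three steps longer, and asymmetric dihydroxylation is ruled out by the terminal alkene. The chosen cut buys the C1' stereocentre and asks only for regioselective epoxide opening beside an ester.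

## Roads not taken

**Alternative 1:** ring contraction of a six-membered enol ether.
- **Cut and key step.** O1–C5 is formed by a 1,2-shift of the ring oxygen in dihydropyran A1. A trivalent iodine reagent (PhI(OAc)2 or PhI(OH)OTs) in MeOH attacks the enol ether β-carbon, and the ring oxygen moves from C1' to C5, leaving C1' as the dimethyl acetal A2.
- **Merits.** Pentyl and palmitate are in place before the ring is made. The 2,3-cis pair is set on a pyran, where it is easy to control. No second alkene is present when the ring forms; in that respect the road is safer than the chosen one.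
- **Weak points.** The C5 configuration depends on which face of a nearly flat enol ether the iodine reagent attacks, steered only by substituents two and three atoms away. After acetal hydrolysis, C1' must be created by adding a nine-carbon organometallic to an epimerisable α-alkoxy aldehyde, beside an ester and with only chelation to control it.
- **Comparison.** The chosen plan has to set against the chemoselectivity advantage that all four stereocentres have a defined origin (chiral pool, reagent, chelate, ring fusion) and that no late carbinol has to be made next to the ester.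

**Alternative 2:** epoxidation of a cyclic enol ether and syn alkyl transfer.
- **Cut and key step.** C2–C1'' (the whole pentyl) and C3–O are cut. Dimethyldioxirane converts dihydrofuran A3 into epoxide A4 on the face away from the C5 side chain. Al(C5H11)3 then opens A4 at C2, delivering pentyl from the oxygen-bound aluminium to give alcohol A5.
- **Merits.** One operation installs pentyl and the C3 hydroxyl cis to each other and leaves C3–OH free for acylation. The endgame (esterification, oxidative removal of the 4-methoxybenzyl group) is shorter than the three steps the chosen plan spends on growing pentyl from a two-carbon stub. In step economy after ring formation this road is better.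
- **Weak points.** Face selection in the epoxidation rests on one substituent across a flat five-membered ring. Furanoid enol ether epoxides are labile. Syn delivery competes with anti opening through the oxocarbenium ion and with β-hydride transfer from a higher trialkylaluminium. A3 needs its own stereocontrolled synthesis.
- **Comparison.** The chosen plan sets against the shorter endgame a 2,3-cis relationship that is enforced by the bicycle instead of resting on two kinetic selectivities.

**Alternative 3:** (3+2) annulation of an allylsilane with an aldehyde.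
- **Cut and key step.** C4–C5 and O1–C2 are cut. The SnCl4 chelate of benzyloxy aldehyde A6 is attacked by the alkene terminus of allylsilane A7, silicon shifts to C3, and the aldehyde oxygen closes on C2 to give silyl tetrahydrofuran A8.
- **Merits.** This is the most convergent road: two fragments of similar size give the ring in one step, with C5 set from C1' by chelation. The chosen plan, entirely linear, cannot match this.
- **Weak points.** Silicon ends up trans to pentyl, so oxidation with retention gives the wrong C3 epimer and an inversion is needed (a Mitsunobu esterification with palmitic acid could do both jobs). Oxidising a PhMe2Si group requires electrophilic dearylation (Hg(OAc)2/peracid or a bromine source), which endangers the terminal alkene. The benzyl ether cannot be removed by hydrogenolysis. A7 must be made in enantioenriched form.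
- **Comparison.** The chosen plan sets against the better convergence that oxygen arrives at C3 with the right configuration and that nothing after the key step threatens the alkene.

Key step: step 6

Assumption: the enantiomer of Ipc2BCl used in step 4 is the one whose enol diisopinocampheylborinate adds to the Si face of the aldehyde.

## Route

Step 1
Reactants: 1 8-bromooct-1-ene; 2 methyl (2R)-oxirane-2-carboxylate
Product: 4 methyl (2R)-2-hydroxyundec-10-enoate, via oct-7-enylmagnesium bromide 3 (not isolated)
Conditions: Mg, THF, rt to 40 °C; then CuI (10 mol %), 2, THF, −78 to −40 °C; aq. NH4Cl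
Reagents that add atoms: none
Why: Copper-catalysed opening of a glycidic ester by an alkylmagnesium halide at the unsubstituted epoxide carbon, where the organocopper species prefers the CH2 terminus to the ester carbonyl at low temperature; the stereocentre is not touched, so the R configuration of 2 becomes that of 4 and later of C1'.

Step 2
Reactants: 4 methyl (2R)-2-hydroxyundec-10-enoate
Product: 5 methyl (2R)-2-[tert-butyl(diphenyl)silyl]oxyundec-10-enoate
Conditions: TBDPSCl, imidazole, DMF, rt
Reagents that add atoms: tert-butyl(chloro)diphenylsilane, CC(C)(C)[Si](Cl)(c1ccccc1)c1ccccc1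
Why: Standard imidazole-promoted silylation of a secondary alcohol; the group blocks this oxygen as a nucleophile in step 6 and tolerates every later reagent until fluoride.

Step 3
Reactants: 5 methyl (2R)-2-[tert-butyl(diphenyl)silyl]oxyundec-10-enoate
Product: 7 (3R)-3-[tert-butyl(diphenyl)silyl]oxydodec-11-en-2-one, via N-methoxy-N-methylamide 6 (not isolated)
Conditions: MeNH(OMe)·HCl, i-PrMgCl, THF, −20 to 0 °C; then MeMgBr, 0 °C; aq. NH4Cl
Reagents that add atoms: methylmagnesium bromide, C[Mg]Br
Why: Weinreb ketone synthesis run in one flask: the chloromagnesium amide converts the ester into 6, and MeMgBr adds once because the magnesium chelate of the tetrahedral adduct survives until work-up; the α-silyloxy centre is not enolised under these conditions.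

Step 4
Reactants: 7 (3R)-3-[tert-butyl(diphenyl)silyl]oxydodec-11-en-2-one; 8 acrolein
Product: 10 (3S,6R)-6-[tert-butyl(diphenyl)silyl]oxy-3-hydroxypentadeca-1,14-dien-5-one, via enol diisopinocampheylborinate 9 (not isolated)
Conditions: Ipc2BCl (enantiomer chosen for (3S,6R)-10), Et3N, Et2O, 0 °C; 8, −78 to −20 °C; then H2O2, MeOH, aq. NaH2PO4/Na2HPO4 (pH 7), 0 °C
Reagents that add atoms: none
Why: Reagent-controlled boron aldol reaction of a methyl ketone: enolisation occurs on the methyl side, the enol borinate adds 1,2 to the enal through a cyclic transition state, and the isopinocampheyl ligands direct it to the Si face of acrolein, which gives 3S; the non-chelating silyloxy centre is expected to exert only a weak bias of its own.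

Step 5
Reactants: 10 (3S,6R)-6-[tert-butyl(diphenyl)silyl]oxy-3-hydroxypentadeca-1,14-dien-5-one
Product: 12 (3S,5R,6R)-6-[tert-butyl(diphenyl)silyl]oxypentadeca-1,14-diene-3,5-diol, via diethylboron chelate 11 (not isolated)
Conditions: Et2BOMe, THF/MeOH (4:1), −78 °C; NaBH4, −78 °C; AcOH, then MeOH co-evaporation
Reagents that add atoms: none
Why: Narasaka–Prasad reduction: the C3 oxygen and the ketone are held in a six-membered boron chelate and external hydride attacks its half-chair axially, giving the 3,5-syn diol, so C3 (S) sets C5 (R).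

Step 6
Reactants: 12 (3S,5R,6R)-6-[tert-butyl(diphenyl)silyl]oxypentadeca-1,14-diene-3,5-diol; 13 carbon monoxide
Product: 14 (3aS,5R,6aS)-5-[(1R)-1-[tert-butyl(diphenyl)silyl]oxydec-9-enyl]tetrahydrofuro[3,2-b]furan-2(3H)-one
Conditions: PdCl2 (10 mol %), CuCl2 (3 equiv), NaOAc (3 equiv), CO (1 atm), AcOH, rt
Reagents that add atoms: none
Why: Divalent palladium binds the C1=C2 alkene beside the allylic C3 hydroxyl, and the C5 hydroxyl adds to C2 in a 5-exo-trig oxypalladation that closes the tetrahydrofuran and leaves a primary alkylpalladium at C1. CO inserts into this C–Pd bond and the acylpalladium is captured by the C3 hydroxyl in a five-membered acyl transfer that closes the γ-lactone and releases zerovalent palladium, which CuCl2 reoxidises while NaOAc buffers the HCl formed. The closest known reaction type is the PdCl2/CuCl2-catalysed oxycarbonylative bicyclisation of pent-4-ene-1,3-diols to 2,6-dioxabicyclo[3.3.0]octan-3-ones, of which 12 is a 1-substituted member. The one new stereocentre, C2 of the tetrahydrofuran (3a of the bicycle), is controlled by C3: only the alkylpalladium whose CH2Pd arm is cis to the C3 hydroxyl can lactonise, a trans-fused five–five system being out of reach, and reversible oxypalladation drains the other diastereomer into this channel. With C2 cis to the C3 oxygen, the syn relationship of the C3 and C5 oxygens from step 5 becomes the 2,5-trans arrangement. Attack at the internal alkene carbon follows from the preference for a five- over a six-membered ring and from Markovnikov addition to a terminal alkene. The step needs chemoselectivity for the allylic alkene over C14=C15: only the former has a hydroxyl placed for intramolecular attack and an allylic oxygen to guide the metal, whereas the remote alkene can react only by slower intermolecular acetoxy- or chloropalladation, and the silylated C6 oxygen cannot close a pyran.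

Step 7
Reactants: 14 (3aS,5R,6aS)-5-[(1R)-1-[tert-butyl(diphenyl)silyl]oxydec-9-enyl]tetrahydrofuro[3,2-b]furan-2(3H)-one
Product: 15 (2S,3S,5R)-5-[(1R)-1-[tert-butyl(diphenyl)silyl]oxydec-9-enyl]-2-(2-hydroxyethyl)tetrahydrofuran-3-ol
Conditions: LiAlH4, THF, 0 °C; H2O, aq. NaOH
Reagents that add atoms: none
Why: Hydride reduction of a γ-lactone to the 1,4-diol; silyl ether and isolated alkenes are inert and no stereocentre is touched.

Step 8
Reactants: 15 (2S,3S,5R)-5-[(1R)-1-[tert-butyl(diphenyl)silyl]oxydec-9-enyl]-2-(2-hydroxyethyl)tetrahydrofuran-3-ol; 16 hexadecanoyl chloride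
Product: 18 (2S,3S,5R)-5-[(1R)-1-[tert-butyl(diphenyl)silyl]oxydec-9-enyl]-2-[2-(4-methylphenyl)sulfonyloxyethyl]tetrahydrofuran-3-yl hexadecanoate, via hydroxy tosylate 17 (not isolated)
Conditions: TsCl (1.1 equiv), pyridine, CH2Cl2, 0 °C; then 16, DMAP (cat.), 0 °C to rt
Reagents that add atoms: 4-methylbenzenesulfonyl chloride, Cc1ccc(cc1)S(=O)(=O)Cl
Why: Sulfonylation discriminates the unhindered primary from the ring-bound secondary hydroxyl, and DMAP-catalysed acylation of the remaining hydroxyl in the same flask installs the palmitate and removes the nucleophile that could otherwise close 17 to a bicyclic ether by intramolecular Williamson reaction.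

Step 9
Reactants: 18 (2S,3S,5R)-5-[(1R)-1-[tert-butyl(diphenyl)silyl]oxydec-9-enyl]-2-[2-(4-methylphenyl)sulfonyloxyethyl]tetrahydrofuran-3-yl hexadecanoate
Product: 19 (2S,3S,5R)-5-[(1R)-1-[tert-butyl(diphenyl)silyl]oxydec-9-enyl]-2-pentyltetrahydrofuran-3-yl hexadecanoate
Conditions: n-Pr2CuLi (from n-PrLi and CuI), Et2O, −40 to −20 °C; aq. NH4Cl
Reagents that add atoms: lithium dipropylcuprate, [Li+].CCC[Cu-]CCC
Why: Substitution of an unhindered primary sulfonate by a lithium dialkylcuprate, a reagent that does not add to esters or isolated alkenes at low temperature; C3''–C5'' are joined to C2'' and the pentyl chain is complete.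

Step 10
Reactants: 19 (2S,3S,5R)-5-[(1R)-1-[tert-butyl(diphenyl)silyl]oxydec-9-enyl]-2-pentyltetrahydrofuran-3-yl hexadecanoate
Product: 20 (2S,3S,5R)-5-[(1R)-1-hydroxydec-9-enyl]-2-pentyltetrahydrofuran-3-yl hexadecanoate
Conditions: Bu4NF, AcOH (1:1), THF, rt
Reagents that add atoms: none
Why: Fluoride-mediated desilylation, buffered with AcOH so that the ester is neither cleaved nor shifted; the freed C1' hydroxyl lies on the ring face opposite the C3 ester and cannot reach it.

## Compound list

1 | 8-bromooct-1-ene | C=CCCCCCCBr | starting material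
2 | methyl (2R)-oxirane-2-carboxylate (methyl (R)-glycidate) | COC(=O)[C@H]1CO1 | starting material
3 | oct-7-enylmagnesium bromide | C=CCCCCCC[Mg]Br | intermediate (not isolated)
4 | methyl (2R)-2-hydroxyundec-10-enoate | C=CCCCCCCC[C@@H](O)C(=O)OC | intermediate
5 | methyl (2R)-2-[tert-butyl(diphenyl)silyl]oxyundec-10-enoate | C=CCCCCCCC[C@@H](O[Si](c1ccccc1)(c1ccccc1)C(C)(C)C)C(=O)OC | intermediate
6 | (2R)-2-[tert-butyl(diphenyl)silyl]oxy-N-methoxy-N-methylundec-10-enamide | C=CCCCCCCC[C@@H](O[Si](c1ccccc1)(c1ccccc1)C(C)(C)C)C(=O)N(C)OC | intermediate (not isolated)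
7 | (3R)-3-[tert-butyl(diphenyl)silyl]oxydodec-11-en-2-one | C=CCCCCCCC[C@@H](O[Si](c1ccccc1)(c1ccccc1)C(C)(C)C)C(C)=O | intermediate
8 | acrolein (prop-2-enal) | C=CC=O | starting material
9 | [(3R)-3-[tert-butyl(diphenyl)silyl]oxydodeca-1,11-dien-2-yl]oxy-bis(2,6,6-trimethylbicyclo[3.1.1]heptan-3-yl)borane (hand of the isopinocampheyl groups not drawn) | C=CCCCCCCC[C@@H](O[Si](c1ccccc1)(c1ccccc1)C(C)(C)C)C(=C)OB(C1CC2CC(C1C)C2(C)C)C1CC2CC(C1C)C2(C)C | intermediate (not isolated)
10 | (3S,6R)-6-[tert-butyl(diphenyl)silyl]oxy-3-hydroxypentadeca-1,14-dien-5-one | C=CCCCCCCC[C@@H](O[Si](c1ccccc1)(c1ccccc1)C(C)(C)C)C(=O)C[C@H](O)C=C | intermediate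
11 | (3S,6R)-6-[tert-butyl(diphenyl)silyl]oxy-3-(diethylboranyloxy)pentadeca-1,14-dien-5-one, boron chelated by the C5 carbonyl | C=CCCCCCCC[C@@H](O[Si](c1ccccc1)(c1ccccc1)C(C)(C)C)C(=O)C[C@H](OB(CC)CC)C=C | intermediate (not isolated)
12 | (3S,5R,6R)-6-[tert-butyl(diphenyl)silyl]oxypentadeca-1,14-diene-3,5-diol | C=CCCCCCCC[C@@H](O[Si](c1ccccc1)(c1ccccc1)C(C)(C)C)[C@H](O)C[C@H](O)C=C | intermediate
13 | carbon monoxide | [C-]#[O+] | starting material
14 | (3aS,5R,6aS)-5-[(1R)-1-[tert-butyl(diphenyl)silyl]oxydec-9-enyl]tetrahydrofuro[3,2-b]furan-2(3H)-one | C=CCCCCCCC[C@@H](O[Si](c3ccccc3)(c3ccccc3)C(C)(C)C)[C@H]1C[C@H](OC2=O)[C@H](C2)O1 | intermediate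
15 | (2S,3S,5R)-5-[(1R)-1-[tert-butyl(diphenyl)silyl]oxydec-9-enyl]-2-(2-hydroxyethyl)tetrahydrofuran-3-ol | C=CCCCCCCC[C@@H](O[Si](c1ccccc1)(c1ccccc1)C(C)(C)C)[C@H]1C[C@H](O)[C@H](CCO)O1 | intermediate
16 | hexadecanoyl chloride (palmitoyl chloride) | CCCCCCCCCCCCCCCC(=O)Cl | starting material
17 | 2-[(2S,3S,5R)-5-[(1R)-1-[tert-butyl(diphenyl)silyl]oxydec-9-enyl]-3-hydroxytetrahydrofuran-2-yl]ethyl 4-methylbenzenesulfonate | C=CCCCCCCC[C@@H](O[Si](c1ccccc1)(c1ccccc1)C(C)(C)C)[C@H]1C[C@H](O)[C@H](CCOS(=O)(=O)c2ccc(C)cc2)O1 | intermediate (not isolated)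
18 | (2S,3S,5R)-5-[(1R)-1-[tert-butyl(diphenyl)silyl]oxydec-9-enyl]-2-[2-(4-methylphenyl)sulfonyloxyethyl]tetrahydrofuran-3-yl hexadecanoate | C=CCCCCCCC[C@@H](O[Si](c1ccccc1)(c1ccccc1)C(C)(C)C)[C@H]1C[C@H](OC(=O)CCCCCCCCCCCCCCC)[C@H](CCOS(=O)(=O)c2ccc(C)cc2)O1 | intermediate
19 | (2S,3S,5R)-5-[(1R)-1-[tert-butyl(diphenyl)silyl]oxydec-9-enyl]-2-pentyltetrahydrofuran-3-yl hexadecanoate | C=CCCCCCCC[C@@H](O[Si](c1ccccc1)(c1ccccc1)C(C)(C)C)[C@H]1C[C@H](OC(=O)CCCCCCCCCCCCCCC)[C@H](CCCCC)O1 | intermediate
20 | (2S,3S,5R)-5-[(1R)-1-hydroxydec-9-enyl]-2-pentyltetrahydrofuran-3-yl hexadecanoate | C=CCCCCCCC[C@@H](O)[C@H]1C[C@H](OC(=O)CCCCCCCCCCCCCCC)[C@H](CCCCC)O1 | target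

## Step count and least certain steps

Total: 10 steps. Longest linear sequence: 10 steps (1 or 2 to 20); the route is fully linear.

**Step 6 (key step).** The most likely failure is engagement of the remote monosubstituted alkene by divalent palladium under CO (intermolecular acetoxy- or chlorocarbonylation, or double-bond migration through a palladium hydride) at a rate comparable to the directed cyclisation. The cyclisation itself may be slowed because the nucleophilic C5 hydroxyl stands next to the bulky silyl ether. The fallback sets out from 12 and returns at 19, forming the ring by an epoxide opening that cannot involve the remote alkene. Hydroxyl-directed epoxidation of the allylic alcohol (Ti(OiPr)4, L-(+)-diisopropyl tartrate, t-BuOOH, CH2Cl2, −20 °C; matched for the 3S carbinol, erythro-selective) should give (1S,3R,4R)-4-[tert-butyl(diphenyl)silyl]oxy-1-[(2R)-oxiran-2-yl]tridec-12-ene-1,3-diol F1. Acid-catalysed 5-exo opening by the C5 hydroxyl (camphorsulfonic acid, CH2Cl2), with inversion at the oxirane CH, should then give (2S,3S,5R)-5-[(1R)-1-[tert-butyl(diphenyl)silyl]oxydec-9-enyl]-2-(hydroxymethyl)tetrahydrofuran-3-ol F2, which has the same 2,3-cis, 2,5-trans pattern. Primary tosylation and palmitoylation as in step 8 lead to [(2S,3S,5R)-5-[(1R)-1-[tert-butyl(diphenyl)silyl]oxydec-9-enyl]-3-hexadecanoyloxytetrahydrofuran-2-yl]methyl 4-methylbenzenesulfonate F3, and n-Bu2CuLi converts F3 into 19.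

**Step 4.** The risk is poor facial selectivity at acrolein: isopinocampheyl control of unsubstituted enol borinates is only moderate, and the α-silyloxy centre may oppose it, so that much material is lost as the 3R epimer. The fallback sets out from 7 and returns at 10, moving the stereocontrol from the C–C bond formation to a resolution. An aldol reaction with (c-C6H11)2BCl/Et3N and 8 gives (6R)-6-[tert-butyl(diphenyl)silyl]oxy-3-hydroxypentadeca-1,14-dien-5-one as a mixture of C3 epimers F4. Sharpless kinetic resolution (Ti(OiPr)4, D-(−)-diisopropyl tartrate, t-BuOOH, CH2Cl2, −20 °C) should then consume the 3R epimer as (1R,4R)-4-[tert-butyl(diphenyl)silyl]oxy-1-hydroxy-1-[(2S)-oxiran-2-yl]tridec-12-en-3-one F5. F5 is removed by chromatography and 10 remains.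

**Step 8.** Two processes threaten the one-flask sequence: incomplete discrimination between the two hydroxyls, and ring closure of hydroxy tosylate 17 to a bicyclic ether before the acyl chloride has reacted. The fallback sets out from 15 and returns at 18, separating the two hydroxyls by protecting groups instead of by rate. Silylation of the primary hydroxyl (t-BuMe2SiCl, imidazole) gives (2S,3S,5R)-2-[2-[tert-butyl(dimethyl)silyl]oxyethyl]-5-[(1R)-1-[tert-butyl(diphenyl)silyl]oxydec-9-enyl]tetrahydrofuran-3-ol F6. Acylation with 16 and DMAP gives (2S,3S,5R)-2-[2-[tert-butyl(dimethyl)silyl]oxyethyl]-5-[(1R)-1-[tert-butyl(diphenyl)silyl]oxydec-9-enyl]tetrahydrofuran-3-yl hexadecanoate F7. HF·pyridine in THF/pyridine removes only the primary silyl group to give (2S,3S,5R)-5-[(1R)-1-[tert-butyl(diphenyl)silyl]oxydec-9-enyl]-2-(2-hydroxyethyl)tetrahydrofuran-3-yl hexadecanoate F8. Tosylation of F8 gives 18.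

**Step 9.** The displacement may be slow enough for the cuprate to decay, or the reagent may attack or enolise the palmitate, or eliminate the sulfonate. The fallback sets out from 15 and returns at 19, making the C–C bond before the ester exists while still denying the C3 oxygen the chance to cyclise. Tosylation followed in the same flask by Et3SiCl/imidazole gives 2-[(2S,3S,5R)-5-[(1R)-1-[tert-butyl(diphenyl)silyl]oxydec-9-enyl]-3-triethylsilyloxytetrahydrofuran-2-yl]ethyl 4-methylbenzenesulfonate F9. n-Pr2CuLi gives tert-butyl-[(1R)-1-[(2R,4S,5S)-5-pentyl-4-triethylsilyloxytetrahydrofuran-2-yl]dec-9-enoxy]diphenylsilane F10. AcOH/THF/H2O removes the triethylsilyl group to give (2S,3S,5R)-5-[(1R)-1-[tert-butyl(diphenyl)silyl]oxydec-9-enyl]-2-pentyltetrahydrofuran-3-ol F11. Acylation of F11 with 16 and DMAP gives 19.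

## Further compounds

F1 | step 6 | (1S,3R,4R)-4-[tert-butyl(diphenyl)silyl]oxy-1-[(2R)-oxiran-2-yl]tridec-12-ene-1,3-diol | C=CCCCCCCC[C@@H](O[Si](c1ccccc1)(c1ccccc1)C(C)(C)C)[C@H](O)C[C@H](O)[C@H]1CO1
F2 | step 6 | (2S,3S,5R)-5-[(1R)-1-[tert-butyl(diphenyl)silyl]oxydec-9-enyl]-2-(hydroxymethyl)tetrahydrofuran-3-ol | C=CCCCCCCC[C@@H](O[Si](c1ccccc1)(c1ccccc1)C(C)(C)C)[C@H]1C[C@H](O)[C@H](CO)O1
F3 | step 6 | [(2S,3S,5R)-5-[(1R)-1-[tert-butyl(diphenyl)silyl]oxydec-9-enyl]-3-hexadecanoyloxytetrahydrofuran-2-yl]methyl 4-methylbenzenesulfonate | C=CCCCCCCC[C@@H](O[Si](c1ccccc1)(c1ccccc1)C(C)(C)C)[C@H]1C[C@H](OC(=O)CCCCCCCCCCCCCCC)[C@H](COS(=O)(=O)c2ccc(C)cc2)O1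
F4 | step 4 | (6R)-6-[tert-butyl(diphenyl)silyl]oxy-3-hydroxypentadeca-1,14-dien-5-one, mixture of C3 epimers | C=CCCCCCCC[C@@H](O[Si](c1ccccc1)(c1ccccc1)C(C)(C)C)C(=O)CC(O)C=C
F5 | step 4 | (1R,4R)-4-[tert-butyl(diphenyl)silyl]oxy-1-hydroxy-1-[(2S)-oxiran-2-yl]tridec-12-en-3-one | C=CCCCCCCC[C@@H](O[Si](c1ccccc1)(c1ccccc1)C(C)(C)C)C(=O)C[C@@H](O)[C@@H]1CO1
F6 | step 8 | (2S,3S,5R)-2-[2-[tert-butyl(dimethyl)silyl]oxyethyl]-5-[(1R)-1-[tert-butyl(diphenyl)silyl]oxydec-9-enyl]tetrahydrofuran-3-ol | C=CCCCCCCC[C@@H](O[Si](c1ccccc1)(c1ccccc1)C(C)(C)C)[C@H]1C[C@H](O)[C@H](CCO[Si](C)(C)C(C)(C)C)O1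
F7 | step 8 | (2S,3S,5R)-2-[2-[tert-butyl(dimethyl)silyl]oxyethyl]-5-[(1R)-1-[tert-butyl(diphenyl)silyl]oxydec-9-enyl]tetrahydrofuran-3-yl hexadecanoate | C=CCCCCCCC[C@@H](O[Si](c1ccccc1)(c1ccccc1)C(C)(C)C)[C@H]1C[C@H](OC(=O)CCCCCCCCCCCCCCC)[C@H](CCO[Si](C)(C)C(C)(C)C)O1
F8 | step 8 | (2S,3S,5R)-5-[(1R)-1-[tert-butyl(diphenyl)silyl]oxydec-9-enyl]-2-(2-hydroxyethyl)tetrahydrofuran-3-yl hexadecanoate | C=CCCCCCCC[C@@H](O[Si](c1ccccc1)(c1ccccc1)C(C)(C)C)[C@H]1C[C@H](OC(=O)CCCCCCCCCCCCCCC)[C@H](CCO)O1
F9 | step 9 | 2-[(2S,3S,5R)-5-[(1R)-1-[tert-butyl(diphenyl)silyl]oxydec-9-enyl]-3-triethylsilyloxytetrahydrofuran-2-yl]ethyl 4-methylbenzenesulfonate | C=CCCCCCCC[C@@H](O[Si](c1ccccc1)(c1ccccc1)C(C)(C)C)[C@H]1C[C@H](O[Si](CC)(CC)CC)[C@H](CCOS(=O)(=O)c2ccc(C)cc2)O1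
F10 | step 9 | tert-butyl-[(1R)-1-[(2R,4S,5S)-5-pentyl-4-triethylsilyloxytetrahydrofuran-2-yl]dec-9-enoxy]diphenylsilane | C=CCCCCCCC[C@@H](O[Si](c1ccccc1)(c1ccccc1)C(C)(C)C)[C@H]1C[C@H](O[Si](CC)(CC)CC)[C@H](CCCCC)O1
F11 | step 9 | (2S,3S,5R)-5-[(1R)-1-[tert-butyl(diphenyl)silyl]oxydec-9-enyl]-2-pentyltetrahydrofuran-3-ol | C=CCCCCCCC[C@@H](O[Si](c1ccccc1)(c1ccccc1)C(C)(C)C)[C@H]1C[C@H](O)[C@H](CCCCC)O1
A1 | alternative 1 | (2S,3S)-2-pentyl-3,4-dihydro-2H-pyran-3-yl hexadecanoate | CCCCC[C@@H]1OC=CC[C@@H]1OC(=O)CCCCCCCCCCCCCCC
A2 | alternative 1 | (2S,3S,5R)-5-(dimethoxymethyl)-2-pentyltetrahydrofuran-3-yl hexadecanoate | COC(OC)[C@H]1C[C@H](OC(=O)CCCCCCCCCCCCCCC)[C@H](CCCCC)O1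
A3 | alternative 2 | (2R)-2-[(1R)-1-(4-methoxybenzyloxy)dec-9-enyl]-2,3-dihydrofuran | C=CCCCCCCC[C@@H](OCc1ccc(OC)cc1)[C@H]1CC=CO1
A4 | alternative 2 | (3R)-3-[(1R)-1-(4-methoxybenzyloxy)dec-9-enyl]-2,6-dioxabicyclo[3.1.0]hexane, oxirane oxygen trans to the side chain | C=CCCCCCCC[C@@H](OCc1ccc(OC)cc1)[C@H]1C[C@@H]2O[C@@H]2O1
A5 | alternative 2 | (2S,3S,5R)-5-[(1R)-1-(4-methoxybenzyloxy)dec-9-enyl]-2-pentyltetrahydrofuran-3-ol | C=CCCCCCCC[C@@H](OCc2ccc(OC)cc2)[C@H]1C[C@H](O)[C@H](CCCCC)O1
A6 | alternative 3 | (2R)-2-(benzyloxy)undec-10-enal | C=CCCCCCCC[C@@H](OCc1ccccc1)C=O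
A7 | alternative 3 | (3R)-3-[dimethyl(phenyl)silyl]oct-1-ene | C=C[C@@H](CCCCC)[Si](C)(C)c1ccccc1
A8 | alternative 3 | [(2S,3R,5R)-5-[(1R)-1-(benzyloxy)dec-9-enyl]-2-pentyltetrahydrofuran-3-yl]-dimethyl-phenylsilane | C=CCCCCCCC[C@@H](OCc2ccccc2)[C@H]1C[C@@H]([Si](C)(C)c2ccccc2)[C@H](CCCCC)O1
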